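**Retrosynthetic overview**

1. Labels: ring A = a1 (C–OMe), a2 (C–H), a3 (C–CH3), a4 (C bearing the depsidone C=O), a5 (C–O of the ether), a6 (C–CH2OH); ring B = b1 (C–O of the ether), b2 (C–O of the ester), b3 (C–CH3), b4 (C–OH), b5 (C bearing the phthalide C=O), b6 (C bearing the lactol carbon).
2. Key disconnection: the five-membered lactone (b6–CH2 and CH2–O) goes back to a depsidone b5-carboxylic acid plus CH2Br2. The plan rests on ring B: b4 carries oxygen, so b6 is the one carbon ortho to the b5 carboxyl that can hold hydrogen. A carboxylate-bound palladium therefore has a single C–H bond to reach, and b1 keeps a hydrogen-bearing neighbour while the diaryl ether is made.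
3. Before it: the ether a5–O–b1 is made by SNAr of a ring A fluoride flanked by ester and formyl groups with a ring B phenol whose only free hydroxyl is at b1; the seven-membered lactone (a4 C=O to b2–O) is closed next. Ring A comes from 3-fluoro-5-methylanisole, ring B from methyl 2,4-dihydroxy-3-methylbenzoate.
4. After it: hydroxylation of the phthalide CH2 through its enolate, removal of benzyl and silyl groups to the racemic lactol, lipase-catalysed dynamic kinetic acetylation to the (R)-acylal, and enzymatic alcoholysis under neutral conditions.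
5. Ring order: depsidone lactone (step 9), then phthalide lactone (step 13).

Key step: step 13

Assumption: the lactol carbon can epimerise by ring–chain tautomerism with the b6-formyl b5-carboxylic acid form, so it is set in the last two steps and released without base or water; the product should be kept cold as a solid.

**Route**

Step 1
Reactants: 1 3-fluoro-5-methylanisole
Product: 2 2-bromo-1-fluoro-5-methoxy-3-methylbenzene
Conditions: NBS, MeCN, 0 °C to rt
Reagents that add atoms: N-bromosuccinimide, O=C1CCC(=O)N1Br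
Why: Electrophilic aromatic bromination in a polar solvent, where the methoxy group should direct the halogen to its para position (between F and CH3) in preference to the two ortho sites.

Step 2
Reactants: 2 2-bromo-1-fluoro-5-methoxy-3-methylbenzene
Product: 4 3-bromo-2-fluoro-6-methoxy-4-methylbenzaldehyde, via aryllithium 3 (not isolated)
Conditions: LiN(iPr)2, THF, −78 °C; DMF, −78 °C; aq. HCl
Reagents that add atoms: lithium diisopropylamide, CC(C)[N-]C(C)C.[Li+] (lithium of 3); N,N-dimethylformamide, CN(C)C=O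
Why: Directed ortho-metalation, in which the hydrogen flanked by F and OMe is the most acidic, the amide base does not exchange bromine, and the aryllithium is stable at −78 °C until it is formylated by DMF.

Step 3
Reactants: 4 3-bromo-2-fluoro-6-methoxy-4-methylbenzaldehyde
Product: 5 4-methoxybenzyl 2-fluoro-3-formyl-4-methoxy-6-methylbenzoate
Conditions: Pd(OAc)2 (cat.), Xantphos, CO (1 atm), 4-methoxybenzyl alcohol, Et3N, toluene, 90 °C
Reagents that add atoms: carbon monoxide, [C-]#[O+]; 4-methoxybenzyl alcohol, COc1ccc(CO)cc1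
Why: Palladium-catalysed alkoxycarbonylation of an aryl bromide (oxidative addition, CO insertion, alcoholysis of the acylpalladium), with a neutral alcohol and an amine base that should leave the activated C–F bond and the aldehyde alone.

Step 4
Reactants: 6 methyl 2,4-dihydroxy-3-methylbenzoate
Product: 7 methyl 2-hydroxy-4-(methoxymethoxy)-3-methylbenzoate
Conditions: MOMCl, iPr2NEt, CH2Cl2, 0 °C to rt
Reagents that add atoms: chloromethyl methyl ether, COCCl
Why: O-Alkylation that should stop at the 4-hydroxyl, because the 2-hydroxyl is held in a hydrogen bond to the ester carbonyl and is unreactive under mild base.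

Step 5
Reactants: 7 methyl 2-hydroxy-4-(methoxymethoxy)-3-methylbenzoate
Product: 8 methyl 5-bromo-2-hydroxy-4-(methoxymethoxy)-3-methylbenzoate
Conditions: NBS, MeCN, 0 °C, dark
Reagents that add atoms: N-bromosuccinimide, O=C1CCC(=O)N1Br
Why: Electrophilic aromatic bromination directed by the free phenol to C5, the only open position para to it and ortho to the MOM ether.

Step 6
Reactants: 8 methyl 5-bromo-2-hydroxy-4-(methoxymethoxy)-3-methylbenzoate
Product: 9 methyl 2-(benzyloxy)-5-bromo-4-(methoxymethoxy)-3-methylbenzoate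
Conditions: BnBr, K2CO3, DMF, 60 °C
Reagents that add atoms: benzyl bromide, BrCc1ccccc1
Why: Williamson etherification of the chelated salicylate hydroxyl, which needs carbonate in DMF with warming and leaves the MOM acetal and the aryl bromide intact.

Step 7
Reactants: 9 methyl 2-(benzyloxy)-5-bromo-4-(methoxymethoxy)-3-methylbenzoate
Product: 11 methyl 2-(benzyloxy)-5-hydroxy-4-(methoxymethoxy)-3-methylbenzoate, via pinacol boronate 10 (not isolated)
Conditions: B2pin2, Pd(dppf)Cl2 (cat.), KOAc, 1,4-dioxane, 90 °C; then THF, aq. H2O2, NaHCO3, 0 °C to rt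
Reagents that add atoms: bis(pinacolato)diboron, CC1(C)OB(OC1(C)C)B1OC(C)(C)C(C)(C)O1 (boryl group of 10); hydrogen peroxide, OO
Why: Miyaura borylation followed by oxidative C–B to C–O conversion (1,2-aryl shift to peroxide oxygen), buffered with bicarbonate so that the methyl ester survives.

Step 8
Reactants: 5 4-methoxybenzyl 2-fluoro-3-formyl-4-methoxy-6-methylbenzoate; 11 methyl 2-(benzyloxy)-5-hydroxy-4-(methoxymethoxy)-3-methylbenzoate
Product: 12 4-methoxybenzyl 2-[4-(benzyloxy)-5-(methoxycarbonyl)-2-(methoxymethoxy)-3-methylphenoxy]-3-formyl-4-methoxy-6-methylbenzoate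
Conditions: K2CO3, DMF, 40 °C
Reagents that add atoms: none
Why: SNAr (addition–elimination) at a fluoride activated by an ortho ester and an ortho formyl group; b1–OH is the only free phenol, so the ether can form only at a5–O–b1, and b1 is hindered on one side only because b6 still carries hydrogen.

Step 9
Reactants: 12 4-methoxybenzyl 2-[4-(benzyloxy)-5-(methoxycarbonyl)-2-(methoxymethoxy)-3-methylphenoxy]-3-formyl-4-methoxy-6-methylbenzoate
Product: 14 methyl 8-(benzyloxy)-4-formyl-3-methoxy-1,9-dimethyl-11-oxo-11H-dibenzo[b,e][1,4]dioxepine-7-carboxylate, via hydroxy acid 13 (not isolated)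
Conditions: CF3CO2H–CH2Cl2 (1:4), C6HMe5, 0 °C to rt; evaporate; (CF3CO)2O, toluene (high dilution), 0 °C to rt
Reagents that add atoms: none
Why: Acidolysis of the 4-methoxybenzyl ester (alkyl–oxygen cleavage, cation trapped by pentamethylbenzene) and of the MOM acetal frees the a4 acid and the b2 phenol, which then lactonise through the mixed trifluoroacetic anhydride to the seven-membered depsidone; the acid is used while a6 is still an aldehyde, because a benzylic C–O bond at a6 would ionise.

Step 10
Reactants: 14 methyl 8-(benzyloxy)-4-formyl-3-methoxy-1,9-dimethyl-11-oxo-11H-dibenzo[b,e][1,4]dioxepine-7-carboxylate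
Product: 15 methyl 8-(benzyloxy)-4-(hydroxymethyl)-3-methoxy-1,9-dimethyl-11-oxo-11H-dibenzo[b,e][1,4]dioxepine-7-carboxylate
Conditions: NaBH4, THF–MeOH (10:1), −30 °C; aq. NH4Cl
Reagents that add atoms: none
Why: Chemoselective hydride reduction, since the aldehyde should be reduced at low temperature much faster than the aryl lactone or the methyl ester.

Step 11
Reactants: 15 methyl 8-(benzyloxy)-4-(hydroxymethyl)-3-methoxy-1,9-dimethyl-11-oxo-11H-dibenzo[b,e][1,4]dioxepine-7-carboxylate
Product: 16 methyl 8-(benzyloxy)-3-methoxy-1,9-dimethyl-11-oxo-4-{[(triisopropylsilyl)oxy]methyl}-11H-dibenzo[b,e][1,4]dioxepine-7-carboxylate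
Conditions: iPr3SiOSO2CF3, 2,6-lutidine, CH2Cl2, −40 to 0 °C
Reagents that add atoms: triisopropylsilyl trifluoromethanesulfonate, CC(C)[Si](OS(=O)(=O)C(F)(F)F)(C(C)C)C(C)C
Why: Silylation of the hindered primary benzylic alcohol with the silyl triflate; the bulky silyl ether has no enolisable hydrogen and should withstand the hot phosphate–bromide medium of step 13 and the amide base of step 14.

Step 12
Reactants: 16 methyl 8-(benzyloxy)-3-methoxy-1,9-dimethyl-11-oxo-4-{[(triisopropylsilyl)oxy]methyl}-11H-dibenzo[b,e][1,4]dioxepine-7-carboxylate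
Product: 17 8-(benzyloxy)-3-methoxy-1,9-dimethyl-11-oxo-4-{[(triisopropylsilyl)oxy]methyl}-11H-dibenzo[b,e][1,4]dioxepine-7-carboxylic acid
Conditions: LiI (anhydrous), pyridine, 110 °C; then cold 0.5 M aq. HCl
Reagents that add atoms: none
Why: SN2 dealkylation of the methyl ester by iodide at the methyl carbon, a non-hydrolytic cleavage that should spare the base-sensitive aryl lactone, the benzyl ether and the silyl ether.

Step 13
Reactants: 17 8-(benzyloxy)-3-methoxy-1,9-dimethyl-11-oxo-4-{[(triisopropylsilyl)oxy]methyl}-11H-dibenzo[b,e][1,4]dioxepine-7-carboxylic acid; 18 dibromomethane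
Product: 20 4-(benzyloxy)-10-methoxy-5,8-dimethyl-11-{[(triisopropylsilyl)oxy]methyl}-1H-isobenzofuro[4,5-b][1,4]benzodioxepine-3,7-dione, via bromomethyl acid 19 (not isolated)
Conditions: Pd(OAc)2 (10 mol %), K2HPO4 (3 equiv), CH2Br2 (solvent), 140 °C, sealed tube
Reagents that add atoms: none
Why: The potassium carboxylate at b5 binds divalent palladium and delivers it to the b6 C–H bond by concerted metalation–deprotonation, giving a five-membered palladacycle; oxidative addition of CH2Br2 to tetravalent palladium and C–C reductive elimination place a bromomethyl group on b6 and return divalent palladium without an external oxidant. The carboxylate then displaces bromide from the bromomethyl group in a 5-exo-tet closure that forms the phthalide lactone. The closest known reaction type is the palladium-catalysed ortho C–H alkylation–lactonisation of benzoic acids with dihaloalkanes. No stereocentre is formed. The step needs site selectivity, and the substrate secures it: b4 carries the benzyloxy group, so b6 is the only C–H bond ortho to the only carboxyl group, and ring A has no acid to direct the metal. The phosphate takes up the HBr, so the silyl ether, the benzyl ether and the seven-membered lactone should pass unchanged.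

Step 14
Reactants: 20 4-(benzyloxy)-10-methoxy-5,8-dimethyl-11-{[(triisopropylsilyl)oxy]methyl}-1H-isobenzofuro[4,5-b][1,4]benzodioxepine-3,7-dione
Product: 22 rac-4-(benzyloxy)-1-hydroxy-10-methoxy-5,8-dimethyl-11-{[(triisopropylsilyl)oxy]methyl}-1H-isobenzofuro[4,5-b][1,4]benzodioxepine-3,7-dione, via potassium enolate 21 (not isolated)
Conditions: KN(SiMe3)2 (1.1 equiv), THF, −78 °C; transfer into 2-(phenylsulfonyl)-3-phenyloxaziridine, THF, −78 °C; AcOH
Reagents that add atoms: potassium bis(trimethylsilyl)amide, C[Si](C)(C)[N-][Si](C)(C)C.[K+] (potassium of 21); 2-(phenylsulfonyl)-3-phenyloxaziridine, O=S(=O)(c1ccccc1)N1OC1c1ccccc1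
Why: The phthalide CH2 is the most acidic C–H bond (its anion is an extended lactone enolate) and is hydroxylated by the N-sulfonyloxaziridine (enolate hydroxylation); inverse addition keeps free enolate away from the product, and the new stereocentre is formed racemic on purpose.

Step 15
Reactants: 22 rac-4-(benzyloxy)-1-hydroxy-10-methoxy-5,8-dimethyl-11-{[(triisopropylsilyl)oxy]methyl}-1H-isobenzofuro[4,5-b][1,4]benzodioxepine-3,7-dione
Product: 23 rac-1,4-dihydroxy-10-methoxy-5,8-dimethyl-11-{[(triisopropylsilyl)oxy]methyl}-1H-isobenzofuro[4,5-b][1,4]benzodioxepine-3,7-dione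
Conditions: H2 (1 atm), 10% Pd/C, EtOAc, rt
Reagents that add atoms: none
Why: Hydrogenolysis of the aryl benzyl ether, which should be much faster than cleavage of the hindered benzylic C–O bonds of the silyl ether and of the closed lactol in a neutral aprotic solvent.

Step 16
Reactants: 23 rac-1,4-dihydroxy-10-methoxy-5,8-dimethyl-11-{[(triisopropylsilyl)oxy]methyl}-1H-isobenzofuro[4,5-b][1,4]benzodioxepine-3,7-dione
Product: 24 rac-1,4-dihydroxy-11-(hydroxymethyl)-10-methoxy-5,8-dimethyl-1H-isobenzofuro[4,5-b][1,4]benzodioxepine-3,7-dione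
Conditions: HF·pyridine, pyridine, THF, 0 °C to rt
Reagents that add atoms: none
Why: Fluoride-driven desilylation under pyridine-buffered conditions that are neither basic enough to open the aryl lactone nor acidic enough to ionise the a6 benzylic C–O bond.

Step 17
Reactants: 24 rac-1,4-dihydroxy-11-(hydroxymethyl)-10-methoxy-5,8-dimethyl-1H-isobenzofuro[4,5-b][1,4]benzodioxepine-3,7-dione
Product: 25 [(1R)-1-acetoxy-4-hydroxy-10-methoxy-5,8-dimethyl-3,7-dioxo-1,3-dihydro-7H-isobenzofuro[4,5-b][1,4]benzodioxepin-11-yl]methyl acetate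
Conditions: immobilised Burkholderia cepacia lipase, vinyl acetate, Et3N (5 mol %), THF–toluene, 40 °C
Reagents that add atoms: vinyl acetate, CC(=O)OC=C
Why: Lipase-catalysed acylative dynamic kinetic resolution of a pseudo-acid lactol: the amine keeps the two lactol enantiomers in equilibrium through the ring-opened formyl carboxylate while the enzyme acetylates one of them (and the primary alcohol). By the empirical size rule for lipase acylation of secondary alcohols (aryl side large, lactone oxygen side medium) that enantiomer should be (R), and the descriptor is unchanged on acetylation.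

Step 18
Reactants: 25 [(1R)-1-acetoxy-4-hydroxy-10-methoxy-5,8-dimethyl-3,7-dioxo-1,3-dihydro-7H-isobenzofuro[4,5-b][1,4]benzodioxepin-11-yl]methyl acetate
Product: 26 (1R)-1,4-dihydroxy-11-(hydroxymethyl)-10-methoxy-5,8-dimethyl-1H-isobenzofuro[4,5-b][1,4]benzodioxepine-3,7-dione
Conditions: immobilised Burkholderia cepacia lipase, n-BuOH, tert-butyl methyl ether, 20 °C
Reagents that add atoms: none
Why: Lipase-catalysed transesterification to butanol, the reverse of step 17, which cleaves acyl–oxygen bonds only, so the C–O bond at the stereocentre is untouched; without base or water the lactol should not ring-open, and the (R) configuration should be kept.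

**Compound list**

1 | 3-fluoro-5-methylanisole | COc1cc(C)cc(F)c1 | starting material
2 | 2-bromo-1-fluoro-5-methoxy-3-methylbenzene | COc1cc(C)c(Br)c(F)c1 | intermediate
3 | (3-bromo-2-fluoro-6-methoxy-4-methylphenyl)lithium | [Li]c1c(F)c(Br)c(C)cc1OC | intermediate (not isolated)
4 | 3-bromo-2-fluoro-6-methoxy-4-methylbenzaldehyde | COc1cc(C)c(Br)c(F)c1C=O | intermediate
5 | 4-methoxybenzyl 2-fluoro-3-formyl-4-methoxy-6-methylbenzoate | COc1cc(C)c(C(=O)OCc2ccc(OC)cc2)c(F)c1C=O | intermediate
6 | methyl 2,4-dihydroxy-3-methylbenzoate | COC(=O)c1ccc(O)c(C)c1O | starting material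
7 | methyl 2-hydroxy-4-(methoxymethoxy)-3-methylbenzoate | COCOc1ccc(C(=O)OC)c(O)c1C | intermediate
8 | methyl 5-bromo-2-hydroxy-4-(methoxymethoxy)-3-methylbenzoate | COCOc1c(Br)cc(C(=O)OC)c(O)c1C | intermediate
9 | methyl 2-(benzyloxy)-5-bromo-4-(methoxymethoxy)-3-methylbenzoate | COCOc1c(Br)cc(C(=O)OC)c(OCc2ccccc2)c1C | intermediate
10 | methyl 2-(benzyloxy)-4-(methoxymethoxy)-3-methyl-5-(4,4,5,5-tetramethyl-1,3,2-dioxaborolan-2-yl)benzoate | COCOc1c(B2OC(C)(C)C(C)(C)O2)cc(C(=O)OC)c(OCc2ccccc2)c1C | intermediate (not isolated)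
11 | methyl 2-(benzyloxy)-5-hydroxy-4-(methoxymethoxy)-3-methylbenzoate | COCOc1c(O)cc(C(=O)OC)c(OCc2ccccc2)c1C | intermediate
12 | 4-methoxybenzyl 2-[4-(benzyloxy)-5-(methoxycarbonyl)-2-(methoxymethoxy)-3-methylphenoxy]-3-formyl-4-methoxy-6-methylbenzoate | COc1cc(C)c(C(=O)OCc2ccc(OC)cc2)c(Oc3cc(C(=O)OC)c(OCc4ccccc4)c(C)c3OCOC)c1C=O | intermediate
13 | 2-[4-(benzyloxy)-2-hydroxy-5-(methoxycarbonyl)-3-methylphenoxy]-3-formyl-4-methoxy-6-methylbenzoic acid | COc1cc(C)c(C(=O)O)c(Oc2cc(C(=O)OC)c(OCc3ccccc3)c(C)c2O)c1C=O | intermediate (not isolated)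
14 | methyl 8-(benzyloxy)-4-formyl-3-methoxy-1,9-dimethyl-11-oxo-11H-dibenzo[b,e][1,4]dioxepine-7-carboxylate | COc1cc(C)c2c(c1C=O)Oc1cc(C(=O)OC)c(OCc3ccccc3)c(C)c1OC2=O | intermediate
15 | methyl 8-(benzyloxy)-4-(hydroxymethyl)-3-methoxy-1,9-dimethyl-11-oxo-11H-dibenzo[b,e][1,4]dioxepine-7-carboxylate | COc1cc(C)c2c(c1CO)Oc1cc(C(=O)OC)c(OCc3ccccc3)c(C)c1OC2=O | intermediate
16 | methyl 8-(benzyloxy)-3-methoxy-1,9-dimethyl-11-oxo-4-{[(triisopropylsilyl)oxy]methyl}-11H-dibenzo[b,e][1,4]dioxepine-7-carboxylate | COc1cc(C)c2c(c1CO[Si](C(C)C)(C(C)C)C(C)C)Oc1cc(C(=O)OC)c(OCc3ccccc3)c(C)c1OC2=O | intermediate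
17 | 8-(benzyloxy)-3-methoxy-1,9-dimethyl-11-oxo-4-{[(triisopropylsilyl)oxy]methyl}-11H-dibenzo[b,e][1,4]dioxepine-7-carboxylic acid (depsidone acid with hydrogen on b6) | COc1cc(C)c2c(c1CO[Si](C(C)C)(C(C)C)C(C)C)Oc1cc(C(=O)O)c(OCc3ccccc3)c(C)c1OC2=O | intermediate
18 | dibromomethane | BrCBr | starting material
19 | 8-(benzyloxy)-6-(bromomethyl)-3-methoxy-1,9-dimethyl-11-oxo-4-{[(triisopropylsilyl)oxy]methyl}-11H-dibenzo[b,e][1,4]dioxepine-7-carboxylic acid | COc1cc(C)c2c(c1CO[Si](C(C)C)(C(C)C)C(C)C)Oc1c(CBr)c(C(=O)O)c(OCc3ccccc3)c(C)c1OC2=O | intermediate (not isolated)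
20 | 4-(benzyloxy)-10-methoxy-5,8-dimethyl-11-{[(triisopropylsilyl)oxy]methyl}-1H-isobenzofuro[4,5-b][1,4]benzodioxepine-3,7-dione (depsidone with ring B fused to the phthalide) | COc1cc(C)c2c(c1CO[Si](C(C)C)(C(C)C)C(C)C)Oc1c(c(C)c(OCc4ccccc4)c3c1COC3=O)OC2=O | intermediate
21 | potassium enolate of 20 (carbanion at the phthalide CH) | COc1cc(C)c2c(c1CO[Si](C(C)C)(C(C)C)C(C)C)Oc1c(c(C)c(OCc4ccccc4)c3c1[CH-]OC3=O)OC2=O.[K+] | intermediate (not isolated)
22 | rac-4-(benzyloxy)-1-hydroxy-10-methoxy-5,8-dimethyl-11-{[(triisopropylsilyl)oxy]methyl}-1H-isobenzofuro[4,5-b][1,4]benzodioxepine-3,7-dione | COc1cc(C)c2c(c1CO[Si](C(C)C)(C(C)C)C(C)C)Oc1c(c(C)c(OCc4ccccc4)c3c1C(O)OC3=O)OC2=O | intermediate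
23 | rac-1,4-dihydroxy-10-methoxy-5,8-dimethyl-11-{[(triisopropylsilyl)oxy]methyl}-1H-isobenzofuro[4,5-b][1,4]benzodioxepine-3,7-dione | COc1cc(C)c2c(c1CO[Si](C(C)C)(C(C)C)C(C)C)Oc1c(c(C)c(O)c3c1C(O)OC3=O)OC2=O | intermediate
24 | rac-1,4-dihydroxy-11-(hydroxymethyl)-10-methoxy-5,8-dimethyl-1H-isobenzofuro[4,5-b][1,4]benzodioxepine-3,7-dione | COc1cc(C)c2c(c1CO)Oc1c(c(C)c(O)c3c1C(O)OC3=O)OC2=O | intermediate
25 | [(1R)-1-acetoxy-4-hydroxy-10-methoxy-5,8-dimethyl-3,7-dioxo-1,3-dihydro-7H-isobenzofuro[4,5-b][1,4]benzodioxepin-11-yl]methyl acetate | COc1cc(C)c2c(c1COC(C)=O)Oc1c(c(C)c(O)c3c1[C@H](OC(C)=O)OC3=O)OC2=O | intermediate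
26 | (1R)-1,4-dihydroxy-11-(hydroxymethyl)-10-methoxy-5,8-dimethyl-1H-isobenzofuro[4,5-b][1,4]benzodioxepine-3,7-dione | COc1cc(C)c2c(c1CO)Oc1c(c(C)c(O)c3c1[C@H](O)OC3=O)OC2=O | target

**Totals**

Total step count: 18.
Longest linear sequence: 15 steps (6 to 26: steps 4–18).

**Steps most likely to fail**

Step 13. The risk is that palladation between the carboxylate and the aryloxy-bearing b1 is slow, so that O-alkylation of the carboxylate by CH2Br2 at 140 °C or loss of the silyl ether takes over. The fallback sets out from 11 and returns at 20; it puts the one-carbon unit on b6 while b1 is still a free phenol.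
- Magnesium-mediated ortho-formylation of 11 (MgCl2, Et3N, paraformaldehyde, MeCN, reflux; b6 is the only free position ortho to the phenol) should give methyl 2-(benzyloxy)-6-formyl-5-hydroxy-4-(methoxymethoxy)-3-methylbenzoate F1.
- NaBH4 (MeOH, 0 °C) should give methyl 2-(benzyloxy)-5-hydroxy-6-(hydroxymethyl)-4-(methoxymethoxy)-3-methylbenzoate F2 (not isolated), which closes onto the neighbouring ester to 7-(benzyloxy)-4-hydroxy-5-(methoxymethoxy)-6-methylisobenzofuran-1(3H)-one F3.
- SNAr of F3 with 5 (K2CO3, DMF) should give 4-methoxybenzyl 2-{[7-(benzyloxy)-5-(methoxymethoxy)-6-methyl-1-oxo-1,3-dihydroisobenzofuran-4-yl]oxy}-3-formyl-4-methoxy-6-methylbenzoate F4.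
- The conditions of step 9 should give 2-{[7-(benzyloxy)-5-hydroxy-6-methyl-1-oxo-1,3-dihydroisobenzofuran-4-yl]oxy}-3-formyl-4-methoxy-6-methylbenzoic acid F5 (not isolated) and from it 4-(benzyloxy)-10-methoxy-5,8-dimethyl-3,7-dioxo-1,3-dihydro-7H-isobenzofuro[4,5-b][1,4]benzodioxepine-11-carbaldehyde F6.
- The conditions of step 10 should give 4-(benzyloxy)-11-(hydroxymethyl)-10-methoxy-5,8-dimethyl-1H-isobenzofuro[4,5-b][1,4]benzodioxepine-3,7-dione F7, and silylation as in step 11 gives 20.

Step 14. The risk is that the enolate is consumed by aldol-type addition to the ring-opened formyl carboxylate that forms on oxygen transfer, or that the amide base attacks the aryl lactone. The fallback sets out from 20 and returns at 22; it introduces the heteroatom in two stages through a product that is not electrophilic. KN(SiMe3)2 (2 equiv, THF, −78 °C) followed by S-phenyl benzenethiosulfonate should give 4-(benzyloxy)-10-methoxy-5,8-dimethyl-1-(phenylthio)-11-{[(triisopropylsilyl)oxy]methyl}-1H-isobenzofuro[4,5-b][1,4]benzodioxepine-3,7-dione F8. Silver-assisted hydrolysis of this monothioacetal (AgNO3, 2,6-lutidine, aqueous acetone, rt) gives lactol 22.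

Step 17. The risk is insufficient enantiodiscrimination or slow turnover of the hindered lactol in the enzyme, with acetylation of both enantiomers or racemisation slower than acylation. The fallback sets out from 24 and returns at 26; the configuration is set by a small-molecule catalyst and the enzyme is kept only for the neutral deacylation. Acylative dynamic kinetic resolution with acetic anhydride, iPr2NEt and the chiral isothiourea HyperBTM (the catalyst enantiomer that delivers the (R)-acylal, chosen on 3-hydroxyphthalide as a model) in CH2Cl2 should acetylate all three hydroxyl groups and give [(1R)-1,4-diacetoxy-10-methoxy-5,8-dimethyl-3,7-dioxo-1,3-dihydro-7H-isobenzofuro[4,5-b][1,4]benzodioxepin-11-yl]methyl acetate F9. Lipase-catalysed butanolysis under the conditions of step 18 then removes the three acetyl groups and gives 26.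

**Further compounds**

F1 | step 13 | methyl 2-(benzyloxy)-6-formyl-5-hydroxy-4-(methoxymethoxy)-3-methylbenzoate | COCOc1c(O)c(C=O)c(C(=O)OC)c(OCc2ccccc2)c1C
F2 | step 13 | methyl 2-(benzyloxy)-5-hydroxy-6-(hydroxymethyl)-4-(methoxymethoxy)-3-methylbenzoate | COCOc1c(O)c(CO)c(C(=O)OC)c(OCc2ccccc2)c1C
F3 | step 13 | 7-(benzyloxy)-4-hydroxy-5-(methoxymethoxy)-6-methylisobenzofuran-1(3H)-one | COCOc1c(O)c2c(c(OCc3ccccc3)c1C)C(=O)OC2
F4 | step 13 | 4-methoxybenzyl 2-{[7-(benzyloxy)-5-(methoxymethoxy)-6-methyl-1-oxo-1,3-dihydroisobenzofuran-4-yl]oxy}-3-formyl-4-methoxy-6-methylbenzoate | COc1cc(C)c(C(=O)OCc2ccc(OC)cc2)c(Oc3c(OCOC)c(C)c(OCc4ccccc4)c5c3COC5=O)c1C=O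
F5 | step 13 | 2-{[7-(benzyloxy)-5-hydroxy-6-methyl-1-oxo-1,3-dihydroisobenzofuran-4-yl]oxy}-3-formyl-4-methoxy-6-methylbenzoic acid | COc1cc(C)c(C(=O)O)c(Oc2c(O)c(C)c(OCc3ccccc3)c4c2COC4=O)c1C=O
F6 | step 13 | 4-(benzyloxy)-10-methoxy-5,8-dimethyl-3,7-dioxo-1,3-dihydro-7H-isobenzofuro[4,5-b][1,4]benzodioxepine-11-carbaldehyde | COc1cc(C)c2c(c1C=O)Oc1c(c(C)c(OCc4ccccc4)c3c1COC3=O)OC2=O
F7 | step 13 | 4-(benzyloxy)-11-(hydroxymethyl)-10-methoxy-5,8-dimethyl-1H-isobenzofuro[4,5-b][1,4]benzodioxepine-3,7-dione | COc1cc(C)c2c(c1CO)Oc1c(c(C)c(OCc4ccccc4)c3c1COC3=O)OC2=O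
F8 | step 14 | 4-(benzyloxy)-10-methoxy-5,8-dimethyl-1-(phenylthio)-11-{[(triisopropylsilyl)oxy]methyl}-1H-isobenzofuro[4,5-b][1,4]benzodioxepine-3,7-dione | COc1cc(C)c2c(c1CO[Si](C(C)C)(C(C)C)C(C)C)Oc1c(c(C)c(OCc4ccccc4)c3c1C(Sc5ccccc5)OC3=O)OC2=O
F9 | step 17 | [(1R)-1,4-diacetoxy-10-methoxy-5,8-dimethyl-3,7-dioxo-1,3-dihydro-7H-isobenzofuro[4,5-b][1,4]benzodioxepin-11-yl]methyl acetate | COc1cc(C)c2c(c1COC(C)=O)Oc1c(c(C)c(OC(C)=O)c3c1[C@H](OC(C)=O)OC3=O)OC2=O
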